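## Retrosynthetic overview

- δ-Tocopherol ⇐ its 6-O-methyl ether (demethylation last).
- The pyran ring is the only ring formed (the arene is bought). It is closed last at C4–C4a by hydroboration / intramolecular B-alkyl Suzuki coupling of an ortho-bromoaryl tertiary allyl ether.
- Key step: the O1–C2 bond and the C2 stereocentre are made together by an intermolecular, branched-selective Pd-catalysed asymmetric allylic etherification of a 2-bromophenol with the whole C20 (E)-phytyl carbonate.
- C4′ and C8′ come unchanged from natural (E,7R,11R)-phytol; the arene comes from 4-methoxy-2-methylphenol.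

Assumption 1: natural (2E,7R,11R)-phytol of ≥97% E purity is purchased.

Assumption 2: the (R,R)-Trost ligand is taken to give the 3R ether from the E-carbonate. I could not verify this sense of induction from first principles; it is checked on the first run by chiral HPLC of 7 against the methyl ether of natural δ-tocopherol. If the sense is opposite, the (S,S)-ligand is used with nothing else changed.

## Route

**Step 1**
Reactants: 1, natural phytol, (2E,7R,11R)-3,7,11,15-tetramethylhexadec-2-en-1-ol
Product: 2, (E)-phytyl methyl carbonate, methyl (2E,7R,11R)-3,7,11,15-tetramethylhexadec-2-en-1-yl carbonate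
Conditions: ClCO2Me, pyridine, CH2Cl2, 0 °C → rt; chromatography (AgNO3–silica if any Z isomer is present)
Reagents that add atoms: methyl chloroformate, COC(=O)Cl
Why: Simple O-acylation of a primary allylic alcohol gives the carbonate leaving group for π-allyl formation without touching the E-olefin or the C7/C11 centres.

**Step 2**
Reactants: 3, 4-methoxy-2-methylphenol
Product: 4, 2-bromo-4-methoxy-6-methylphenol
Conditions: NBS (1.0 equiv), i-Pr2NH (10 mol%), CH2Cl2, 0 °C
Reagents that add atoms: N-bromosuccinimide, O=C1CCC(=O)N1Br
Why: Amine-mediated ortho-selective electrophilic bromination of a phenol puts Br at the only free position ortho to OH (the para position is blocked by OMe), which is the future C4a.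

**Step 3 (key step)**
Reactants: 2, (E)-phytyl methyl carbonate (1.2 equiv); 4, 2-bromo-4-methoxy-6-methylphenol
Product: 5, 1-bromo-5-methoxy-3-methyl-2-{[(3R,7R,11R)-3,7,11,15-tetramethylhexadec-1-en-3-yl]oxy}benzene (branched tertiary aryl ether)
Conditions: Pd2(dba)3·CHCl3 (2 mol%), (R,R)-DACH-phenyl Trost ligand (6 mol%), CH2Cl2 (0.1 M), 0 °C → rt; stop at full conversion of 4
Reagents that add atoms: none (both partners are numbered; CO2 and MeOH are lost)
Why: Trost Pd-catalysed asymmetric allylic alkylation with a phenol nucleophile: Pd(0) ionises the E-carbonate to a 3,3-disubstituted π-allyl (chain syn, methyl anti) whose two faces interconvert by η3–η1–η3 slip through the CH2 terminus, and the chiral ligand pocket directs the phenoxide to the substituted terminus of one face, so C3 (the future C2) is set R by catalyst control while C7/C11 are remote spectators and the aryl bromide is inert to this catalyst at rt.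

**Step 4**
Reactants: 5, the (3R) tertiary allyl aryl ether
Product: 6, 9-[(3S,7R,11R)-3-(2-bromo-4-methoxy-6-methylphenoxy)-3,7,11,15-tetramethylhexadecyl]-9-borabicyclo[3.3.1]nonane (not isolated; the descriptor changes from R to S only because of CIP priorities, no bond at the stereocentre is touched)
Conditions: 9-BBN dimer (1.5 equiv B–H), THF, 0 → 50 °C
Reagents that add atoms: 9-borabicyclo[3.3.1]nonane, B1C2CCCC1CCC2
Why: Anti-Markovnikov hydroboration of the monosubstituted vinyl group by 9-BBN puts boron on the terminal carbon (the future C4) and removes the allylic ether, so Pd(0) can no longer re-ionise the stereocentre.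

**Step 5**
Reactants: 6, the B-alkyl-9-BBN (same pot as step 4)
Product: 7, δ-tocopherol methyl ether, (2R)-6-methoxy-2,8-dimethyl-2-[(4R,8R)-4,8,12-trimethyltridecyl]chromane
Conditions: aq. K3PO4 (3 M, first to quench residual B–H), then Pd(OAc)2 (5 mol%), SPhos (10 mol%), THF/H2O, 0.03 M, 65 °C; ethanolamine work-up
Reagents that add atoms: none
Why: Intramolecular B-alkyl Suzuki–Miyaura coupling forms the C4–C4a bond and closes the six-membered pyran ring by reductive elimination from a seven-membered palladacycle, with an electron-rich biarylphosphine to drive oxidative addition of the electron-rich aryl bromide and no bond to C2 broken.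

**Step 6**
Reactants: 7, δ-tocopherol methyl ether
Product: 8, δ-tocopherol, (2R)-2,8-dimethyl-2-[(4R,8R)-4,8,12-trimethyltridecyl]chroman-6-ol
Conditions: NaSEt (8 equiv), degassed DMF, 140 °C, Ar; then aq. NH4Cl
Reagents that add atoms: none
Why: Thiolate SN2 O-demethylation attacks only the methyl carbon of the aryl methyl ether, so the tertiary C2–O bond cannot ionise and no stereocentre is at risk under these basic, non-Lewis-acidic conditions.

## Compound list

1 | natural phytol, (2E,7R,11R)-3,7,11,15-tetramethylhexadec-2-en-1-ol | OC/C=C(\C)CCC[C@H](C)CCC[C@H](C)CCCC(C)C | starting material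
2 | (E)-phytyl methyl carbonate | COC(=O)OC/C=C(\C)CCC[C@H](C)CCC[C@H](C)CCCC(C)C | intermediate
3 | 4-methoxy-2-methylphenol | COc1ccc(O)c(C)c1 | starting material
4 | 2-bromo-4-methoxy-6-methylphenol | COc1cc(C)c(O)c(Br)c1 | intermediate
5 | 1-bromo-5-methoxy-3-methyl-2-{[(3R,7R,11R)-3,7,11,15-tetramethylhexadec-1-en-3-yl]oxy}benzene | COc1cc(C)c(O[C@](C)(CCC[C@H](C)CCC[C@H](C)CCCC(C)C)C=C)c(Br)c1 | intermediate
6 | 9-[(3S,7R,11R)-3-(2-bromo-4-methoxy-6-methylphenoxy)-3,7,11,15-tetramethylhexadecyl]-9-BBN | COc1cc(C)c(O[C@](C)(CCC[C@H](C)CCC[C@H](C)CCCC(C)C)CCB2C3CCCC2CCC3)c(Br)c1 | intermediate (not isolated)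
7 | (2R,4′R,8′R)-δ-tocopherol methyl ether | Cc1cc(OC)cc2c1O[C@](C)(CCC[C@H](C)CCC[C@H](C)CCCC(C)C)CC2 | intermediate
8 | (2R,4′R,8′R)-δ-tocopherol | Cc1cc(O)cc2c1O[C@](C)(CCC[C@H](C)CCC[C@H](C)CCCC(C)C)CC2 | target

## Summary

Total step count: 6 (steps 4 and 5 run in one pot, so 5 isolations).
Longest linear sequence: 5 steps (1 → 2 → 5 → 6 → 7 → 8).

Three steps most likely to fail:

1. **Step 3 (asymmetric allylic etherification).** The nucleophile is a 2,6-disubstituted phenol attacking a tertiary π-allyl terminus, so branched/linear ratio and diastereoselectivity at C2 are uncertain, and Pd can re-ionise the product and erode both. Any linear ether is purged at steps 4–5 because it does not cyclise; the 2S epimer would need chiral HPLC at 7.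
   Fallback: set C2 by reagent control instead. Sharpless epoxidation of phytol with D-(−)-DET gives the (2R,3R)-epoxide, and Red-Al opening gives the (3R)-1,3-diol. The primary alcohol is converted to the iodide and coupled (Cu catalysis) with an ortho-bromoaryl Grignard. The ring is then closed at O1–C8a by Pd-catalysed intramolecular C–O coupling of the tertiary alcohol, which leaves C2 untouched.

2. **Step 5 (intramolecular B-alkyl Suzuki).** Possible problems are hydrodebromination, protodeboronation, β-hydride elimination and oligomers.
   Fallback: close the ring by electrophilic aromatic substitution. Run the etherification with the non-brominated phenol 3 (also less hindered), hydroborate/oxidise the vinyl group to the carboxylic acid, cyclise by intramolecular Friedel–Crafts acylation to the chroman-4-one, and deoxygenate the ketone to CH2.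

3. **Step 6 (demethylation).** The very electron-rich aryl methyl ether may react slowly, and the phenoxide product is air-sensitive.
   Fallback: change the protecting-group strategy. Carry the 6-OH as a benzyl ether (from 4-benzyloxy-2-methylphenol through the same sequence) and finish with neutral hydrogenolysis (H2, Pd/C).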